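Remark on the chemistry: C3 is (S) in 16 (priorities C2 > C1' > C4 > H), and the same order holds in 12 to 15, so the descriptor stays (S). The structures of 5, 10 and 12 were rebuilt atom by atom from 16 and needed no correction.

Remark on the chemistry: the (5aS,10bR) triazolium salt is written for step 9. Which antipode delivers (3S)-12 is to be settled in a trial run, and the (5aR,10bS) salt is used if the sense is opposite (both come from commercial cis-1-amino-2-indanol).

## Structural features

Abruquinone B (16) is an isoflavan quinone. Its chroman has a benzo ring (ring A, C4a to C8a) with methoxy groups at C6, C7 and C8 and a dihydropyran ring (ring C: O1, C2, C3, C4). C3 is joined by one C–C bond to C1' of a 2,3-dimethoxy-1,4-benzoquinone (ring B; carbonyls at C2' and C5', methoxy groups at C3' and C4'). The only stereocentre is C3 (S), flanked by the methylene groups C2 and C4, so the task is one of absolute configuration at a carbon without a heteroatom. The quinone is the fragile group (electrophilic, reducible, sensitive to base and nucleophiles) and should appear last. Whenever C2 is a carbonyl carbon (lactone, aldehyde), C3–H is benzylic and alpha to C=O, hence acidic, and the stereocentre can be lost. Before oxidation, ring B is almost the same arene as ring A (a 1,2,3,4-tetraoxygenated 5-alkylbenzene). Both can therefore come from one phenol, but an oxidant can tell them apart only if ring B alone has a free hydroxyl group. The real difficulty is to set and keep C3 and to differentiate two near-identical electron-rich rings. The key step exploits O1–C8a–C4a–C4 of ring A as a latent ortho-quinone methide and C2–C3 (ring B on C3) as an arylacetyl enolate, so ring C closes by a formal [4+2] annulation at the lactone level with C3 set by a chiral carbene.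

## Logic of the disconnections

16 ⇒ 15. The two quinone carbonyls are traced back to the C2'–OH and the C5'–OCH3 of a phenol; in the forward sense the O–CH3 bond at C5' is broken. The cut is made here because the quinone would not survive hydride, phosphine or hydrogen. The gain is that ring B of 15 is an ordinary arene. The demand is that the oxidant touch ring B only, which is met because ring A has no free hydroxyl group in 15.

15 ⇒ 14. The O–CH2Ph bond at C2' is cut. The benzyl group masks the ring B oxygen through the fluoride, hydride and Mitsunobu steps and keeps the two phenolic oxygens distinct. The forward step must cleave a benzyl ether without opening ring C, which has no benzylic C–O bond.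

14 ⇒ 13. The O1–C2 bond of ring C is cut. Closing the ether from an open diol avoids a lactol or an oxocarbenium ion at C2; the first opens to an alpha-aryl aldehyde and the second can lose the C3 proton to a 4H-chromene, and either would scramble C3. The forward step needs the C8a hydroxyl as the only free phenol and substitution at the primary carbon C2 only.

13 ⇒ 12. C2 is returned from CH2OH to the lactone carbonyl and the acyl O1–C2 bond is restored. This is the oxidation level that the annulation delivers. The forward reduction must be faster than enolisation of the lactone.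

12 ⇒ 5 + 10 (through 11). C3–C4 and O1–C2 are cut. This divides the molecule into two one-ring halves of equal size and assigns ring C, two skeletal bonds and the stereocentre to one catalytic step. The forward step demands catalyst control of the enolate face, slow release of 11, and a medium too weakly basic to epimerise 12.

5 ⇒ 4 ⇒ 3 ⇒ 2. The C4–Br bond, the C4–H bond made by reduction and the O–Si bond are cut in turn. The silyl group is the fluoride trigger and the bromide the leaving group. The reduction must not let silicon migrate to the new benzylic oxygen, and 5, a para-methoxybenzyl-type bromide, must be used fresh.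

10 ⇒ 9 ⇒ 8 ⇒ 6 ⇒ 2. The C2–N acyl bond, the nitrile (back from the acid), the C2–C3 bond (one-carbon homologation of the aldehyde) and the O–benzyl bond are cut. The acyl imidazole is an isolable acyl donor for the carbene, and the homologation supplies C2.

2 ⇒ 1. The aryl–CHO bond is cut. The formyl carbon becomes C4 in one arm and C3 in the other, and 1 has a single free ortho position, so no regiochemical question arises.

## Other disconnections considered

Alternative 1: The cut is at C3–C1', with a temporary C4–O bond, so 16 is viewed as the opened and oxidised form of a cis-pterocarpan.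
- Forward step: 6,7,8-trimethoxy-2H-chromene A1 and 2,3-dimethoxy-1,4-benzoquinone A2 would be joined by the chiral Lewis acid TiCl2(TADDOLate), made from TiCl2(OiPr)2 and the tartrate-derived diol TADDOL. C3 of A1 would attack the titanium-bound quinone and the quinone oxygen would close onto the benzylic cation at C4, giving the cis-(6aS,11aS)-pterocarpan A3. Hydrogenolysis of the benzylic C11a–O bond would give hydroquinone A4, and mild oxidation 16.
- In favour: A1 should come from 1 in two steps and A2 from 1 in one, so the whole route is about six steps. Ring B enters at the quinone level without protecting groups, A2 is symmetrical, and C6a of A3 has no acidifying carbonyl next to it.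
- Against: the asymmetric form of this cycloaddition usually needs a full equivalent of the chiral titanium complex and depends on two-point binding of the quinone. A chromene as electron-rich as A1 may react by an unselective background path or by electron transfer, [2+2] and [5+2] adducts are side channels of the reaction class, and C11a–O must be cleaved in an oxidation-prone hydroquinone monoether.
- Comparison: on step economy and on configurational stability after the key step, Alternative 1 is the better plan. The chosen plan is longer but places the C–C bond formation inside a catalytic cycle on a covalently bound chiral enolate, and each of its steps has a close precedent on this substitution pattern.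

Alternative 2: The cuts are at C4–C4a and C3–C1' around a two-carbon vinylboron unit; C2 and the O1–C2 bond come later.
- Forward step: the aryllithium from 2-(benzyloxy)-1-bromo-3,4,5-trimethoxybenzene A5 would add to vinylboronic acid pinacol ester A7. The ate complex would couple with 1-bromo-3,4,5-trimethoxy-2-(methoxymethoxy)benzene A6 under Pd(OAc)2, a chiral MandyPhos ligand and NaOTf. The arylpalladium species, formed by oxidative addition to zerovalent palladium, would trigger a 1,2-shift of the ring B aryl from boron to carbon and give boronate A8. Matteson homologation, oxidation and removal of the methoxymethyl group would then meet the chosen route at 13.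
- In favour: three simple components, catalytic asymmetric induction, and stereospecific 1,2-shifts. The stereocentre is never alpha to a carbonyl group, and with about eleven steps the plan is equal to or slightly better than the chosen one in length.
- Against: the migrating aryl group carries an ortho benzyloxy group and the electrophile A6 is ortho-substituted and electron-rich, both at the edge of what this coupling tolerates. Direct cross-coupling at boron or beta-hydride elimination could compete. No ring closes, C2 has to be inserted afterwards into a hindered secondary benzylic boronate, and an aryllithium at low temperature is required.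
- Comparison: mechanistically the alternative rests on a palladium-induced metallate shift and the chosen plan on an enolate addition with ring closure. The chosen plan forms ring C, two bonds and the stereocentre at once and is metal-free, whereas the alternative needs three further steps to reach the same diol.

Alternative 3: The cut is the C5–C6 bond of ring A, with the whole ring traced back to a four-membered ring.
- Forward step: a side-chain alkenyllithium would add to dimethyl squarate A9, and silylation would give cyclobutenone A10. Heating would open it to a dienylketene whose ketene carbon (C6) bonds to the alkene terminus (C5), giving phenol A11 with the C8a oxygen silylated and the C6 hydroxyl free. Methylation of that hydroxyl and removal of both silyl groups would again arrive at 13.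
- In favour: the key step is thermal and reagent-free with fixed regiochemistry, the ring A oxygens are differentiated (useful for congeners), and no stereochemical risk attaches to the key step itself. On these points it is the equal or the better of the chosen plan.
- Against: the step creates no stereocentre and none of the bonds that join the three parts. C3 would have to be set beforehand, for example by an auxiliary-controlled alkylation of a derivative of 9, so the arylacetic acid is needed anyway and about ten more steps follow. Ring A is rebuilt although it is available as a phenol.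
- Comparison: at well over fifteen steps and with an aromatic ring made from scratch, the alternative loses clearly to the chosen plan in step economy and in convergence.

Key step: step 9

## Route

Step 1
Reactants: 1 2,3,4-trimethoxyphenol
Product: 2 2-hydroxy-3,4,5-trimethoxybenzaldehyde
Conditions: MgCl2, Et3N, (CH2O)n, THF, reflux; then aq. HCl
Reagents that add atoms: paraformaldehyde (formaldehyde equivalent), C=O
Why: Casnati–Skattebøl ortho-formylation: the magnesium phenoxide delivers formaldehyde to the only free ortho position (the para position carries OMe) and a second formaldehyde oxidises the hydroxymethyl intermediate by hydride transfer.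

Step 2
Reactants: 2 2-hydroxy-3,4,5-trimethoxybenzaldehyde
Product: 3 2-(tert-butyldimethylsilyloxy)-3,4,5-trimethoxybenzaldehyde
Conditions: TBSCl, imidazole, DMF, rt
Reagents that add atoms: tert-butyldimethylsilyl chloride, CC(C)(C)[Si](C)(C)Cl
Why: Imidazole-promoted silylation of a phenol; the aryl silyl ether is the later fluoride trigger.

Step 3
Reactants: 3 2-(tert-butyldimethylsilyloxy)-3,4,5-trimethoxybenzaldehyde
Product: 4 [2-(tert-butyldimethylsilyloxy)-3,4,5-trimethoxyphenyl]methanol
Conditions: i-Bu2AlH, CH2Cl2, −78 °C; aq. potassium sodium tartrate
Reagents that add atoms: none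
Why: Hydride reduction of the aldehyde; the aluminium alkoxide formed at −78 °C is too weakly nucleophilic to attack silicon, so the 1,5-shift of the silyl group to the benzylic oxygen, which free alkoxides trigger, should be avoided.

Step 4
Reactants: 4 [2-(tert-butyldimethylsilyloxy)-3,4,5-trimethoxyphenyl]methanol
Product: 5 [6-(bromomethyl)-2,3,4-trimethoxyphenoxy](tert-butyl)dimethylsilane
Conditions: CBr4, PPh3, CH2Cl2, 0 °C; short pad of deactivated silica, used at once
Reagents that add atoms: carbon tetrabromide, BrC(Br)(Br)Br
Why: Appel bromination (SN2 on the alkoxyphosphonium ion) under neutral conditions that spare the aryl silyl ether; the para-methoxybenzyl-type bromide is labile and is not stored.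

Step 5
Reactants: 2 2-hydroxy-3,4,5-trimethoxybenzaldehyde
Product: 6 2-benzyloxy-3,4,5-trimethoxybenzaldehyde
Conditions: BnBr, K2CO3, DMF, 60 °C
Reagents that add atoms: benzyl bromide, BrCc1ccccc1
Why: Williamson etherification of the phenoxide; the benzyl ether withstands fluoride, carbene, hydride and Mitsunobu conditions and leaves later by neutral hydrogenolysis.

Step 6
Reactants: 6 2-benzyloxy-3,4,5-trimethoxybenzaldehyde
Product: 8 2-(2-benzyloxy-3,4,5-trimethoxyphenyl)acetonitrile, via vinylformamide 7 (not isolated)
Conditions: TosMIC, KOt-Bu, DME, −50 °C to −30 °C; then MeOH, reflux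
Reagents that add atoms: p-toluenesulfonylmethyl isocyanide (TosMIC), Cc1ccc(cc1)S(=O)(=O)C[N+]#[C-]
Why: van Leusen reductive cyanation: the TosMIC anion adds to the aldehyde, the oxazoline opens to 7, and methoxide then removes the formyl group, sulfinate leaves and the ketenimine tautomerises to the nitrile; the cold aprotic first stage suppresses elimination to the 5-aryloxazole.

Step 7
Reactants: 8 2-(2-benzyloxy-3,4,5-trimethoxyphenyl)acetonitrile
Product: 9 2-(2-benzyloxy-3,4,5-trimethoxyphenyl)acetic acid
Conditions: KOH, EtOH/H2O, reflux; then aq. HCl to pH 2
Reagents that add atoms: potassium hydroxide, [K+].[OH-]; water, O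
Why: Base hydrolysis of the nitrile through the amide; benzyl and methyl aryl ethers are inert to hydroxide.

Step 8
Reactants: 9 2-(2-benzyloxy-3,4,5-trimethoxyphenyl)acetic acid
Product: 10 1-[2-(2-benzyloxy-3,4,5-trimethoxyphenyl)acetyl]imidazole
Conditions: CDI, THF, rt; freed from imidazole by a cold aqueous wash and crystallisation
Reagents that add atoms: 1,1'-carbonyldiimidazole, O=C(n1ccnc1)n1ccnc1
Why: Acyl transfer through the carbonic mixed anhydride, which loses CO2 and acylates imidazole; N-acylimidazoles of arylacetic acids are isolable and are the acyl donors the carbene needs.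

Step 9
Reactants: 5 [6-(bromomethyl)-2,3,4-trimethoxyphenoxy](tert-butyl)dimethylsilane, 10 1-[2-(2-benzyloxy-3,4,5-trimethoxyphenyl)acetyl]imidazole
Product: 12 (3S)-3-(2-benzyloxy-3,4,5-trimethoxyphenyl)-6,7,8-trimethoxychroman-2-one, via ortho-quinone methide 11 (not isolated)
Conditions: (5aS,10bR)-2-mesityl-5a,10b-dihydro-4H,6H-indeno[2,1-b][1,2,4]triazolo[4,3-d][1,4]oxazin-2-ium tetrafluoroborate (15 mol %), CsF, 18-crown-6, 4 Å MS, THF, −20 °C; 5 in excess
Reagents that add atoms: none
Why: Fluoride, made soluble by the crown ether, removes the silyl group of 5 and the phenoxide expels bromide by 1,4-elimination to give 11, while the carbene freed from the triazolium salt is acylated by 10 and the released imidazolide deprotonates the acyl azolium to the (Z)-azolium enolate. The enolate carbon (future C3) adds to the methylene terminus C4 of 11, ring A rearomatises, and the C8a phenoxide attacks the acyl carbon C2 and releases the carbene. The closest known reaction type is the carbene-catalysed formal [4+2] annulation of acyl-imidazole-derived azolium enolates with ortho-quinone methides made by fluoride from silylated ortho-hydroxybenzyl bromides, which gives 3-substituted 3,4-dihydrocoumarins. The pyranone ring closes as a formal hetero-[4+2] (O1, C8a, C4a, C4 from 11; C3, C2 from the enolate), with the last bond O1–C2 formed by 6-exo-trig O-acylation. C3 is the only new stereocentre and is under catalyst control: the fused aminoindane blocks one face of the planar enolate and the N-aryl group fixes its geometry, so 11 approaches the open face; C4 is unsubstituted, so no diastereoselectivity is at stake. The step needs C- over O-alkylation of the enolate, capture of 11 faster than its dimerisation or its trapping by imidazole, and survival of the acidic C3–H; slow heterogeneous release of 11 from an excess of 5, the single free ortho position of ring A, the low temperature and the weakly basic medium serve these ends, and the electron-rich ring B lowers the acidity of C3–H. The benzyl ether keeps the ring B oxygen from lactonising onto the acyl azolium.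

Step 10
Reactants: 12 (3S)-3-(2-benzyloxy-3,4,5-trimethoxyphenyl)-6,7,8-trimethoxychroman-2-one
Product: 13 (2S)-2-(2-benzyloxy-3,4,5-trimethoxyphenyl)-3-(2-hydroxy-3,4,5-trimethoxyphenyl)propan-1-ol
Conditions: 12 added to LiAlH4, THF, −20 °C to 0 °C; aq. potassium sodium tartrate under argon
Reagents that add atoms: none
Why: LiAlH4 reduction of an aryl ester: hydride adds to the lactone carbonyl, the phenoxide is expelled and the aldehyde is reduced at once; with hydride always in excess at low temperature, reduction should outrun enolisation, and afterwards C3 no longer has a carbonyl next to it.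

Step 11
Reactants: 13 (2S)-2-(2-benzyloxy-3,4,5-trimethoxyphenyl)-3-(2-hydroxy-3,4,5-trimethoxyphenyl)propan-1-ol
Product: 14 (3S)-3-(2-benzyloxy-3,4,5-trimethoxyphenyl)-6,7,8-trimethoxychroman
Conditions: PPh3, DIAD, THF, 0 °C to rt
Reagents that add atoms: none
Why: Intramolecular Mitsunobu etherification (6-exo-tet): the primary alcohol is activated as the alkoxyphosphonium ion and displaced by the ring A phenoxide; C3 is not the reacting carbon and is untouched, and the benzylated ring B oxygen cannot form the competing dihydrobenzofuran.

Step 12
Reactants: 14 (3S)-3-(2-benzyloxy-3,4,5-trimethoxyphenyl)-6,7,8-trimethoxychroman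
Product: 15 2,3,4-trimethoxy-6-[(3S)-6,7,8-trimethoxychroman-3-yl]phenol
Conditions: H2 (1 atm), Pd/C, EtOAc, rt; used directly
Reagents that add atoms: none
Why: Hydrogenolysis of the benzyl aryl ether on palladium on carbon; ring C has no benzylic C–O bond (O1 is bound to C2 and to the arene) and should survive.

Step 13
Reactants: 15 2,3,4-trimethoxy-6-[(3S)-6,7,8-trimethoxychroman-3-yl]phenol
Product: 16 abruquinone B, 2,3-dimethoxy-5-[(3S)-6,7,8-trimethoxychroman-3-yl]cyclohexa-2,5-diene-1,4-dione
Conditions: PhI(OAc)2, MeCN/H2O, 0 °C
Reagents that add atoms: water, O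
Why: Hypervalent iodine oxidation of a para-methoxyphenol: ligand exchange at iodine, attack of water at the para carbon C5' and loss of methanol from the hemiketal give the para-quinone; ring A has no free hydroxyl group and should not be oxidised at 0 °C, and C3 is not involved.

## Compound list

1 | 2,3,4-trimethoxyphenol | COc1ccc(O)c(OC)c1OC | starting material
2 | 2-hydroxy-3,4,5-trimethoxybenzaldehyde | COc1cc(C=O)c(O)c(OC)c1OC | intermediate
3 | 2-(tert-butyldimethylsilyloxy)-3,4,5-trimethoxybenzaldehyde | COc1cc(C=O)c(O[Si](C)(C)C(C)(C)C)c(OC)c1OC | intermediate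
4 | [2-(tert-butyldimethylsilyloxy)-3,4,5-trimethoxyphenyl]methanol | COc1cc(CO)c(O[Si](C)(C)C(C)(C)C)c(OC)c1OC | intermediate
5 | [6-(bromomethyl)-2,3,4-trimethoxyphenoxy](tert-butyl)dimethylsilane | COc1cc(CBr)c(O[Si](C)(C)C(C)(C)C)c(OC)c1OC | intermediate
6 | 2-benzyloxy-3,4,5-trimethoxybenzaldehyde | COc1cc(C=O)c(OCc2ccccc2)c(OC)c1OC | intermediate
7 | N-[2-(2-benzyloxy-3,4,5-trimethoxyphenyl)-1-(4-methylphenylsulfonyl)ethenyl]formamide (alkene geometry not defined) | COc1cc(C=C(NC=O)S(=O)(=O)c2ccc(C)cc2)c(OCc2ccccc2)c(OC)c1OC | intermediate (not isolated)
8 | 2-(2-benzyloxy-3,4,5-trimethoxyphenyl)acetonitrile | COc1cc(CC#N)c(OCc2ccccc2)c(OC)c1OC | intermediate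
9 | 2-(2-benzyloxy-3,4,5-trimethoxyphenyl)acetic acid | COc1cc(CC(=O)O)c(OCc2ccccc2)c(OC)c1OC | intermediate
10 | 1-[2-(2-benzyloxy-3,4,5-trimethoxyphenyl)acetyl]imidazole | COc1cc(CC(=O)n2ccnc2)c(OCc2ccccc2)c(OC)c1OC | intermediate
11 | 2,3,4-trimethoxy-6-methylidenecyclohexa-2,4-dien-1-one | C=C1C=C(OC)C(OC)=C(OC)C1=O | intermediate (not isolated)
12 | (3S)-3-(2-benzyloxy-3,4,5-trimethoxyphenyl)-6,7,8-trimethoxychroman-2-one | COc1cc([C@@H]2Cc3cc(OC)c(OC)c(OC)c3OC2=O)c(OCc2ccccc2)c(OC)c1OC | intermediate
13 | (2S)-2-(2-benzyloxy-3,4,5-trimethoxyphenyl)-3-(2-hydroxy-3,4,5-trimethoxyphenyl)propan-1-ol | COc1cc([C@@H](CO)Cc2cc(OC)c(OC)c(OC)c2O)c(OCc2ccccc2)c(OC)c1OC | intermediate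
14 | (3S)-3-(2-benzyloxy-3,4,5-trimethoxyphenyl)-6,7,8-trimethoxychroman | COc1cc([C@H]2COc3c(cc(OC)c(OC)c3OC)C2)c(OCc2ccccc2)c(OC)c1OC | intermediate
15 | 2,3,4-trimethoxy-6-[(3S)-6,7,8-trimethoxychroman-3-yl]phenol | COc1cc([C@H]2COc3c(cc(OC)c(OC)c3OC)C2)c(O)c(OC)c1OC | intermediate
16 | abruquinone B, 2,3-dimethoxy-5-[(3S)-6,7,8-trimethoxychroman-3-yl]cyclohexa-2,5-diene-1,4-dione | COC1=C(OC)C(=O)C([C@H]2COc3c(cc(OC)c(OC)c3OC)C2)=CC1=O | target

## Step count and least certain steps

Total step count: 13. Longest linear sequence: 10 steps (steps 1, 5, 6, 7, 8, 9, 10, 11, 12, 13).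

**Step 9 (key step).** Three things are most likely to go wrong:
- insufficient facial discrimination, because the ortho benzyloxy group twists ring B out of the enolate plane;
- erosion of configuration by imidazole- or fluoride-mediated enolisation of the lactone after ring closure;
- self-condensation of the quinone methide outrunning the annulation.

The fallback replaces catalyst control by auxiliary control; it sets out from 9 and 5 and comes back at 13. Acid 9 is activated with pivaloyl chloride and Et3N and coupled with lithiated (4S)-4-benzyl-1,3-oxazolidin-2-one to give (4S)-4-benzyl-3-[2-(2-benzyloxy-3,4,5-trimethoxyphenyl)acetyl]-1,3-oxazolidin-2-one F1. Its sodium (Z)-enolate (NaN(SiMe3)2, THF, −78 °C) is alkylated by 5 on the face away from the benzyl group of the auxiliary to give (4S)-4-benzyl-3-[(2S)-2-(2-benzyloxy-3,4,5-trimethoxyphenyl)-3-[2-(tert-butyldimethylsilyloxy)-3,4,5-trimethoxyphenyl]propanoyl]-1,3-oxazolidin-2-one F2. LiBH4 removes the auxiliary to give (2S)-2-(2-benzyloxy-3,4,5-trimethoxyphenyl)-3-[2-(tert-butyldimethylsilyloxy)-3,4,5-trimethoxyphenyl]propan-1-ol F3, and n-Bu4NF frees the phenol to give 13.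

**Step 6.** The oxazoline intermediate may eliminate sulfinate to a 5-aryloxazole instead of opening, or the hindered, electron-rich aldehyde may add the TosMIC anion too slowly. The fallback is a Wittig homologation; it sets out from 6 and comes back at 9. Methoxymethylenetriphenylphosphorane (from Ph3PCH2OMe chloride and KOt-Bu) gives the enol ether 2-benzyloxy-3,4,5-trimethoxy-1-(2-methoxyethenyl)benzene F4. Aqueous acid hydrolyses it to 2-(2-benzyloxy-3,4,5-trimethoxyphenyl)acetaldehyde F5, and Pinnick oxidation (NaClO2, NaH2PO4, 2-methyl-2-butene) gives 9.

**Step 3 (with step 4).** The silyl group may migrate from the phenolic to the benzylic oxygen during or after the reduction, and the bromide made from 4 ionises easily. The fallback never exposes a free benzylic alkoxide next to the aryl silyl ether; it sets out from 2 and comes back at 5. NaBH4 reduces 2 to 2-(hydroxymethyl)-4,5,6-trimethoxyphenol F6. Excess TBSCl and imidazole give the bis-silyl ether tert-butyl{[2-(tert-butyldimethylsilyloxy)-3,4,5-trimethoxyphenyl]methoxy}dimethylsilane F7. Ph3PBr2 in CH2Cl2 then converts only the benzylic silyl ether into the bromide, giving 5.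

**Step 13.** Attack at the ortho methoxy carbon C3' (ortho-quinone formation) or further oxidation of the product in the aqueous medium may compete. The fallback separates oxidation from quinone release; it sets out from 15 and comes back at 16. PhI(OAc)2 in methanol traps the phenoxonium ion at the para carbon to give the isolable quinone monoketal 2,3,4,4-tetramethoxy-6-[(3S)-6,7,8-trimethoxychroman-3-yl]cyclohexa-2,5-dien-1-one F8. Dilute aqueous acid in acetone then hydrolyses the ketal to 16 without any oxidant present.

## Further compounds

F1 | step 9 | (4S)-4-benzyl-3-[2-(2-benzyloxy-3,4,5-trimethoxyphenyl)acetyl]-1,3-oxazolidin-2-one | COc1cc(CC(=O)N2[C@@H](Cc3ccccc3)COC2=O)c(OCc2ccccc2)c(OC)c1OC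
F2 | step 9 | (4S)-4-benzyl-3-[(2S)-2-(2-benzyloxy-3,4,5-trimethoxyphenyl)-3-[2-(tert-butyldimethylsilyloxy)-3,4,5-trimethoxyphenyl]propanoyl]-1,3-oxazolidin-2-one | COc1cc([C@H](Cc2cc(OC)c(OC)c(OC)c2O[Si](C)(C)C(C)(C)C)C(=O)N2[C@@H](Cc3ccccc3)COC2=O)c(OCc2ccccc2)c(OC)c1OC
F3 | step 9 | (2S)-2-(2-benzyloxy-3,4,5-trimethoxyphenyl)-3-[2-(tert-butyldimethylsilyloxy)-3,4,5-trimethoxyphenyl]propan-1-ol | COc1cc([C@H](Cc2cc(OC)c(OC)c(OC)c2O[Si](C)(C)C(C)(C)C)CO)c(OCc2ccccc2)c(OC)c1OC
F4 | step 6 | 2-benzyloxy-3,4,5-trimethoxy-1-(2-methoxyethenyl)benzene (E/Z mixture) | COC=Cc1cc(OC)c(OC)c(OC)c1OCc1ccccc1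
F5 | step 6 | 2-(2-benzyloxy-3,4,5-trimethoxyphenyl)acetaldehyde | COc1cc(CC=O)c(OCc2ccccc2)c(OC)c1OC
F6 | step 3 | 2-(hydroxymethyl)-4,5,6-trimethoxyphenol | COc1cc(CO)c(O)c(OC)c1OC
F7 | step 3 | tert-butyl{[2-(tert-butyldimethylsilyloxy)-3,4,5-trimethoxyphenyl]methoxy}dimethylsilane | COc1cc(CO[Si](C)(C)C(C)(C)C)c(O[Si](C)(C)C(C)(C)C)c(OC)c1OC
F8 | step 13 | 2,3,4,4-tetramethoxy-6-[(3S)-6,7,8-trimethoxychroman-3-yl]cyclohexa-2,5-dien-1-one | COC1=C(OC)C(OC)(OC)C=C([C@H]2COc3c(cc(OC)c(OC)c3OC)C2)C1=O
A1 | alternative 1 | 6,7,8-trimethoxy-2H-chromene | COc1cc2C=CCOc2c(OC)c1OC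
A2 | alternative 1 | 2,3-dimethoxy-1,4-benzoquinone | COC1=C(OC)C(=O)C=CC1=O
A3 | alternative 1 | cis-(6aS,11aS)-2,3,4,9,10-pentamethoxypterocarpan-8-ol | Oc1cc2c(c(OC)c1OC)O[C@H]3[C@@H]2COc2c3cc(OC)c(OC)c2OC
A4 | alternative 1 | 2,3-dimethoxy-5-[(3S)-6,7,8-trimethoxychroman-3-yl]benzene-1,4-diol | COc1c(O)cc([C@H]2COc3c(cc(OC)c(OC)c3OC)C2)c(O)c1OC
A5 | alternative 2 | 2-(benzyloxy)-1-bromo-3,4,5-trimethoxybenzene | COc1cc(Br)c(OCc2ccccc2)c(OC)c1OC
A6 | alternative 2 | 1-bromo-3,4,5-trimethoxy-2-(methoxymethoxy)benzene | COc1cc(Br)c(OCOC)c(OC)c1OC
A7 | alternative 2 | vinylboronic acid pinacol ester, 2-ethenyl-4,4,5,5-tetramethyl-1,3,2-dioxaborolane | C=CB1OC(C)(C)C(C)(C)O1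
A8 | alternative 2 | 2-[(1S)-1-(2-benzyloxy-3,4,5-trimethoxyphenyl)-2-[3,4,5-trimethoxy-2-(methoxymethoxy)phenyl]ethyl]-4,4,5,5-tetramethyl-1,3,2-dioxaborolane | COc1cc([C@H](Cc2cc(OC)c(OC)c(OC)c2OCOC)B2OC(C)(C)C(C)(C)O2)c(OCc2ccccc2)c(OC)c1OC
A9 | alternative 3 | dimethyl squarate, 3,4-dimethoxycyclobut-3-ene-1,2-dione | COC1=C(OC)C(=O)C1=O
A10 | alternative 3 | 4-[(4S)-4-(2-benzyloxy-3,4,5-trimethoxyphenyl)-5-(tert-butyldimethylsilyloxy)pent-1-en-2-yl]-4-(tert-butyldimethylsilyloxy)-2,3-dimethoxycyclobut-2-en-1-one (both epimers at the ring carbon) | COC1=C(OC)C(O[Si](C)(C)C(C)(C)C)(C(=C)C[C@H](CO[Si](C)(C)C(C)(C)C)c2cc(OC)c(OC)c(OC)c2OCc2ccccc2)C1=O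
A11 | alternative 3 | 5-[(2S)-2-(2-benzyloxy-3,4,5-trimethoxyphenyl)-3-(tert-butyldimethylsilyloxy)propyl]-4-(tert-butyldimethylsilyloxy)-2,3-dimethoxyphenol | COc1c(O)cc(C[C@H](CO[Si](C)(C)C(C)(C)C)c2cc(OC)c(OC)c(OC)c2OCc2ccccc2)c(O[Si](C)(C)C(C)(C)C)c1OC
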